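The cyclohexene is numbered C1 (quaternary; methyl and vinyl arm), C2, C3, C4 (methyl-bearing sp2), C5, C6 (methine carrying coumarin B). The plan cuts C1–C2 and C5–C6: a quaternary C1 flanked by the C2–C3 ethylene and an sp2 C4 is the imprint of an α-branched aldehyde annulated with methyl vinyl ketone. One amine-catalysed Michael–aldol operation closes the carbocycle, forms both bonds and sets C1, giving a 4,4-disubstituted cyclohexenone. Its precursor is racemic 3-silyloxy-2-methylpropanal. The oxymethyl arm then tethers a phosphonoacetate that delivers the coumarin B carbons to C6 cis to itself, and is finally oxidised and olefinated to the vinyl link to coumarin A.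

Key step: step 3

Remark: locants C1–C6 in the text are those defined above; locants inside compound names follow nomenclature.
Remark: compounds 1, 4, 9, 11 and 22 are taken as purchasable.
Remark: for step 3 the (1S,2S) catalyst is written on the assumption that it delivers the (S)-enone; if a pilot run should show the opposite sense, the (1R,2R) antipode is used.

Step 1
Reactants: 1 2-methylpropane-1,3-diol
Product: 2 rac-3-[(tert-butyldimethylsilyl)oxy]-2-methylpropan-1-ol
Conditions: NaH (1.0 equiv), THF, 0 °C → rt; then TBSCl (1.0 equiv), rt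
Reagents that add atoms: tert-butyldimethylsilyl chloride, CC(C)(C)[Si](C)(C)Cl
Why: Deprotonation gives the poorly soluble monosodium alkoxide of the symmetric diol, which is silylated once (nucleophilic substitution at silicon), and since the stereocentre is erased in step 3 the racemate suffices.

Step 2
Reactants: 2 rac-3-[(tert-butyldimethylsilyl)oxy]-2-methylpropan-1-ol
Product: 3 rac-3-[(tert-butyldimethylsilyl)oxy]-2-methylpropanal
Conditions: TEMPO (10 mol %), PhI(OAc)2 (1.1 equiv), CH2Cl2, rt
Reagents that add atoms: none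
Why: TEMPO-catalysed oxoammonium oxidation with PhI(OAc)2 as the terminal oxidant should stop at the aldehyde and leave the silyl ether intact.

Step 3
Reactants: 3 rac-3-[(tert-butyldimethylsilyl)oxy]-2-methylpropanal, 4 methyl vinyl ketone
Product: 7 (4S)-4-{[(tert-butyldimethylsilyl)oxy]methyl}-4-methylcyclohex-2-en-1-one, via keto aldehyde 5 (not isolated), via aldol adduct 6 (not isolated)
Conditions: 1-[(1S,2S)-2-aminocyclohexyl]-3-[3,5-bis(trifluoromethyl)phenyl]thiourea (20 mol %), PhCO2H (20 mol %), 4 (2 equiv, slow addition), toluene, rt; then 50 °C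
Reagents that add atoms: none
Why: The primary amine condenses with racemic 3 to a trisubstituted enamine, which erases the α-stereocentre so that both enantiomers of 3 converge, and its nucleophilic carbon adds to the β-carbon of thiourea-bound 4 (Michael addition), forming C1–C2 and the quaternary C1 and, after hydrolysis, keto aldehyde 5. The closest known reaction type is the amine-catalysed asymmetric Robinson annulation of α,α-disubstituted aldehydes with methyl vinyl ketone to 4,4-disubstituted cyclohex-2-enones. The ring closes by a 6-(enolendo)-exo-trig aldol addition of the methyl-ketone carbon C5 to the aldehyde carbon C6 (giving 6), and loss of water then installs C5=C6 in conjugation with the C4 carbonyl. The only new stereocentre, C1, is set under catalyst control, because the diamine backbone fixes which enamine face meets the hydrogen-bonded enone. The step needs a single enamine geometry, and the substrate secures this through allylic strain, which turns the bulky silyloxymethyl group away from the N-substituent and leaves methyl syn to nitrogen. Because the aldehyde carbon of 5 bears no α-hydrogen, only one aldol direction can give a six-membered ring, so regiochemistry is not at issue.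

Step 4
Reactants: 7 (4S)-4-{[(tert-butyldimethylsilyl)oxy]methyl}-4-methylcyclohex-2-en-1-one
Product: 8 (4S)-4-(hydroxymethyl)-4-methylcyclohex-2-en-1-one
Conditions: HCl (5 mol %, from AcCl), MeOH, 0 °C → rt
Reagents that add atoms: none
Why: Acid-catalysed methanolysis (transetherification at silicon) removes the primary silyl group without ever forming the free alkoxide, which in this vinylogous β-hydroxy ketone could fragment by retro-aldol loss of formaldehyde under basic fluoride conditions.

Step 5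
Reactants: 8 (4S)-4-(hydroxymethyl)-4-methylcyclohex-2-en-1-one, 9 2-(diethoxyphosphoryl)acetic acid
Product: 10 [(1S)-1-methyl-4-oxocyclohex-2-en-1-yl]methyl 2-(diethoxyphosphoryl)acetate
Conditions: DCC (1.2 equiv), DMAP (10 mol %), CH2Cl2, 0 °C → rt
Reagents that add atoms: none
Why: Steglich esterification, in which the carbodiimide activates acid 9 and DMAP transfers the acyl group, should acylate the neopentyl primary alcohol under near-neutral conditions that spare the enone.

Step 6
Reactants: 11 2,4-dihydroxy-3-methoxybenzaldehyde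
Product: 12 2-hydroxy-3-methoxy-4-[(triisopropylsilyl)oxy]benzaldehyde
Conditions: TIPSCl (1.05 equiv), imidazole, DMF, 0 °C
Reagents that add atoms: triisopropylsilyl chloride, CC(C)[Si](Cl)(C(C)C)C(C)C
Why: O-Silylation should occur at the 4-hydroxyl only, because it is the more acidic and more accessible phenol while the 2-hydroxyl is held in a hydrogen bond to the formyl group.

Step 7
Reactants: 12 2-hydroxy-3-methoxy-4-[(triisopropylsilyl)oxy]benzaldehyde
Product: 13 3-methoxy-2-[(4-methoxybenzyl)oxy]-4-[(triisopropylsilyl)oxy]benzaldehyde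
Conditions: 4-MeOC6H4CH2Cl, K2CO3, Bu4NI (cat.), DMF, rt
Reagents that add atoms: 4-methoxybenzyl chloride, COc1ccc(CCl)cc1
Why: Williamson ether synthesis on the remaining chelated phenol installs an acid-labile 4-methoxybenzyl ether that is orthogonal to the aryl silyl ether and inert to the triflation and coupling steps ahead.

Step 8
Reactants: 10 [(1S)-1-methyl-4-oxocyclohex-2-en-1-yl]methyl 2-(diethoxyphosphoryl)acetate, 13 3-methoxy-2-[(4-methoxybenzyl)oxy]-4-[(triisopropylsilyl)oxy]benzaldehyde
Product: 15 (4E,4aR,8aS)-4-{3-methoxy-2-[(4-methoxybenzyl)oxy]-4-[(triisopropylsilyl)oxy]benzylidene}-8a-methyl-4a,5,8,8a-tetrahydro-1H-isochromene-3,6(4H,7H)-dione (cis-fused), via lactone phosphonate 14 (not isolated)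
Conditions: NaH (1.05 equiv), THF (0.02 M), 0 °C → rt; then 13, rt → 45 °C
Reagents that add atoms: none
Why: Tandem intramolecular Michael addition and Horner–Wadsworth–Emmons olefination, in which the tethered phosphonoacetate anion attacks C6 axially from the face of the oxymethyl arm in a 6-exo-trig closure that can only give the cis-fused lactone (C6 set under control of C1), and the phosphonate anion of 14 formed by proton transfer then olefinates 13 to the conjugated (E)-arylidene lactone.

Step 9
Reactants: 15 the (E)-arylidene keto lactone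
Product: 16 (4E,4aR,8aS)-4-{3-methoxy-2-[(4-methoxybenzyl)oxy]-4-[(triisopropylsilyl)oxy]benzylidene}-8a-methyl-3-oxo-3,4,4a,7,8,8a-hexahydro-1H-isochromen-6-yl trifluoromethanesulfonate
Conditions: Tf2O (1.3 equiv), 2,6-di-tert-butyl-4-methylpyridine (1.5 equiv), CH2Cl2, −20 → 20 °C
Reagents that add atoms: trifluoromethanesulfonic anhydride, O=S(=O)(OS(=O)(=O)C(F)(F)F)C(F)(F)F
Why: Enol triflate formation with Tf2O and a hindered pyridine base passes through the more stable enol, which in a cis-fused bicycle with an angular methyl group lies on the ring-fusion side (C4=C5), as in the enolisation of cis-fused 3-keto steroids and cis-2-decalones.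

Step 10
Reactants: 16 the C4=C5 enol triflate
Product: 17 (4E,4aR,8aS)-4-{3-methoxy-2-[(4-methoxybenzyl)oxy]-4-[(triisopropylsilyl)oxy]benzylidene}-6,8a-dimethyl-1,4,4a,7,8,8a-hexahydro-3H-isochromen-3-one
Conditions: MeZnCl (2 equiv), Pd(PPh3)4 (5 mol %), THF, rt → 50 °C
Reagents that add atoms: methylzinc chloride, C[Zn]Cl
Why: Negishi cross-coupling, in which the enol triflate adds oxidatively to zerovalent palladium, methyl is transferred from zinc and reductive elimination forms the C4–CH3 bond, should fix the C4=C5 alkene without touching the lactone or the ethers.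

Step 11
Reactants: 17 the methylated (E)-arylidene lactone
Product: 18 (4E,4aR,8aS)-4-{2-hydroxy-3-methoxy-4-[(triisopropylsilyl)oxy]benzylidene}-6,8a-dimethyl-1,4,4a,7,8,8a-hexahydro-3H-isochromen-3-one
Conditions: CF3CO2H (10 vol %), anisole (5 equiv), CH2Cl2, 0 °C
Reagents that add atoms: none
Why: Acidolysis of the 4-methoxybenzyl ether, with anisole trapping the benzylic cation by Friedel–Crafts alkylation, should free the ortho-phenol while the aryl silyl ether survives dilute acid.

Step 12
Reactants: 18 the (E)-configured ortho-hydroxybenzylidene lactone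
Product: 20 {(1S,2R)-2-[8-methoxy-2-oxo-7-[(triisopropylsilyl)oxy]-2H-chromen-3-yl]-1,4-dimethylcyclohex-3-en-1-yl}methanol, via Z-phenol 19 (not isolated)
Conditions: hν (350 nm, Pyrex), degassed MeCN (2 mM), rt
Reagents that add atoms: none
Why: Photochemical E-to-Z isomerisation of the ortho-hydroxycinnamate chromophore places the phenol next to the lactone carbonyl, and transesterification (the lactone-to-coumarin rearrangement known for α-(2-hydroxybenzylidene) lactones) should then form coumarin B and release the C1 hydroxymethyl group, draining the photoequilibrium.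

Step 13
Reactants: 20 the coumarin B alcohol
Product: 21 (1S,2R)-2-[8-methoxy-2-oxo-7-[(triisopropylsilyl)oxy]-2H-chromen-3-yl]-1,4-dimethylcyclohex-3-ene-1-carbaldehyde
Conditions: Dess–Martin periodinane, NaHCO3, CH2Cl2, 0 °C → rt
Reagents that add atoms: none
Why: Dess–Martin oxidation should convert the hindered neopentyl alcohol into an aldehyde that has no α-hydrogen and therefore cannot epimerise.

Step 14
Reactants: 11 2,4-dihydroxy-3-methoxybenzaldehyde, 22 ethyl 2-(triphenyl-λ5-phosphanylidene)propanoate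
Product: 25 7-hydroxy-8-methoxy-3-methyl-2H-chromen-2-one, via E-cinnamate 23 (not isolated), via Z-cinnamate 24 (not isolated)
Conditions: PhNEt2, reflux (215 °C)
Reagents that add atoms: none
Why: Wittig olefination with the stabilised ylide gives the ortho-hydroxycinnamate, which at the reflux temperature isomerises about the double bond and lactonises, a standard one-pot entry to 3-methylcoumarins.

Step 15
Reactants: 25 7-hydroxy-8-methoxy-3-methyl-2H-chromen-2-one
Product: 26 8-methoxy-3-methyl-7-[(triisopropylsilyl)oxy]-2H-chromen-2-one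
Conditions: TIPSCl, imidazole, DMF, rt
Reagents that add atoms: triisopropylsilyl chloride, CC(C)[Si](Cl)(C(C)C)C(C)C
Why: O-Silylation of the single phenol protects it for the base-mediated olefination and lowers the electron density of the ring before the bromination.

Step 16
Reactants: 26 8-methoxy-3-methyl-7-[(triisopropylsilyl)oxy]-2H-chromen-2-one
Product: 27 3-(bromomethyl)-8-methoxy-7-[(triisopropylsilyl)oxy]-2H-chromen-2-one
Conditions: NBS (1.05 equiv), AIBN (5 mol %), PhCF3, reflux
Reagents that add atoms: N-bromosuccinimide, O=C1CCC(=O)N1Br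
Why: Wohl–Ziegler bromination should be selective for the 3-methyl group, because hydrogen abstraction there gives a radical that is allylic to the C3=C4 bond.

Step 17
Reactants: 27 3-(bromomethyl)-8-methoxy-7-[(triisopropylsilyl)oxy]-2H-chromen-2-one
Product: 28 diethyl ({8-methoxy-2-oxo-7-[(triisopropylsilyl)oxy]-2H-chromen-3-yl}methyl)phosphonate
Conditions: P(OEt)3 (neat), 130 °C
Reagents that add atoms: triethyl phosphite, CCOP(OCC)OCC
Why: Michaelis–Arbuzov reaction of the reactive allylic bromide with triethyl phosphite should give the phosphonate with loss of bromoethane.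

Step 18
Reactants: 21 the coumarin B aldehyde, 28 the coumarin A phosphonate
Product: 29 8-methoxy-3-[(E)-2-{(1R,2R)-2-[8-methoxy-2-oxo-7-[(triisopropylsilyl)oxy]-2H-chromen-3-yl]-1,4-dimethylcyclohex-3-en-1-yl}ethenyl]-7-[(triisopropylsilyl)oxy]-2H-chromen-2-one
Conditions: 28 (1.5 equiv), NaN(SiMe3)2 (1.4 equiv), THF, −78 °C; then 21, −78 °C → rt
Reagents that add atoms: none
Why: Horner–Wadsworth–Emmons olefination of the non-enolisable aldehyde with the semi-stabilised allylic phosphonate anion should give the (E)-alkene, because the adducts equilibrate before syn-elimination of phosphate, and the anion is preformed with a slight deficit of base so that no free amide can attack the doubly allylic C6–H.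

Step 19
Reactants: 29 the bis(triisopropylsilyl) ether of the target
Product: 30 7-hydroxy-3-[(E)-2-[(1R,2R)-2-(7-hydroxy-8-methoxy-2-oxo-2H-chromen-3-yl)-1,4-dimethylcyclohex-3-en-1-yl]ethenyl]-8-methoxy-2H-chromen-2-one (CNP0264408.1)
Conditions: Bu4NF (2.5 equiv), AcOH (2.5 equiv), THF, 0 °C
Reagents that add atoms: none
Why: Fluoride-induced desilylation (formation of the strong Si–F bond) should cleave both aryl silyl ethers, and the acetic acid buffer keeps the two lactones closed and the alkenes in place.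

Compound list
1 | 2-methylpropane-1,3-diol | CC(CO)CO | starting material
2 | rac-3-[(tert-butyldimethylsilyl)oxy]-2-methylpropan-1-ol | CC(CO)CO[Si](C)(C)C(C)(C)C | intermediate
3 | rac-3-[(tert-butyldimethylsilyl)oxy]-2-methylpropanal | CC(CO[Si](C)(C)C(C)(C)C)C=O | intermediate
4 | methyl vinyl ketone (but-3-en-2-one) | C=CC(C)=O | starting material
5 | (2R)-2-{[(tert-butyldimethylsilyl)oxy]methyl}-2-methyl-5-oxohexanal | CC(C)(C)[Si](C)(C)OC[C@@](C=O)(C)CCC(C)=O | intermediate
6 | (4R)-4-{[(tert-butyldimethylsilyl)oxy]methyl}-3-hydroxy-4-methylcyclohexan-1-one (both C3 epimers) | CC(C)(C)[Si](C)(C)OC[C@@]1(C)CCC(=O)CC1O | intermediate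
7 | (4S)-4-{[(tert-butyldimethylsilyl)oxy]methyl}-4-methylcyclohex-2-en-1-one | CC(C)(C)[Si](C)(C)OC[C@@]1(C)CCC(=O)C=C1 | intermediate
8 | (4S)-4-(hydroxymethyl)-4-methylcyclohex-2-en-1-one | OC[C@@]1(C)CCC(=O)C=C1 | intermediate
9 | 2-(diethoxyphosphoryl)acetic acid | CCOP(=O)(OCC)CC(=O)O | starting material
10 | [(1S)-1-methyl-4-oxocyclohex-2-en-1-yl]methyl 2-(diethoxyphosphoryl)acetate | CCOP(=O)(OCC)CC(=O)OC[C@@]1(C)CCC(=O)C=C1 | intermediate
11 | 2,4-dihydroxy-3-methoxybenzaldehyde | COc1c(O)ccc(C=O)c1O | starting material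
12 | 2-hydroxy-3-methoxy-4-[(triisopropylsilyl)oxy]benzaldehyde | COc1c(O[Si](C(C)C)(C(C)C)C(C)C)ccc(C=O)c1O | intermediate
13 | 3-methoxy-2-[(4-methoxybenzyl)oxy]-4-[(triisopropylsilyl)oxy]benzaldehyde | COc1ccc(COc2c(C=O)ccc(O[Si](C(C)C)(C(C)C)C(C)C)c2OC)cc1 | intermediate
14 | diethyl [(4aR,8aS)-8a-methyl-3,6-dioxooctahydro-1H-isochromen-4-yl]phosphonate (cis-fused, both C4 epimers) | O=C1OC[C@@]2(C)CCC(=O)C[C@H]2C1P(=O)(OCC)OCC | intermediate
15 | (4E,4aR,8aS)-4-{3-methoxy-2-[(4-methoxybenzyl)oxy]-4-[(triisopropylsilyl)oxy]benzylidene}-8a-methyl-4a,5,8,8a-tetrahydro-1H-isochromene-3,6(4H,7H)-dione | O=C1OC[C@@]2(C)CCC(=O)C[C@H]2/C1=C\c1ccc(O[Si](C(C)C)(C(C)C)C(C)C)c(OC)c1OCc1ccc(OC)cc1 | intermediate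
16 | (4E,4aR,8aS)-4-{3-methoxy-2-[(4-methoxybenzyl)oxy]-4-[(triisopropylsilyl)oxy]benzylidene}-8a-methyl-3-oxo-3,4,4a,7,8,8a-hexahydro-1H-isochromen-6-yl trifluoromethanesulfonate | O=C1OC[C@@]2(C)CCC(OS(=O)(=O)C(F)(F)F)=C[C@H]2/C1=C\c1ccc(O[Si](C(C)C)(C(C)C)C(C)C)c(OC)c1OCc1ccc(OC)cc1 | intermediate
17 | (4E,4aR,8aS)-4-{3-methoxy-2-[(4-methoxybenzyl)oxy]-4-[(triisopropylsilyl)oxy]benzylidene}-6,8a-dimethyl-1,4,4a,7,8,8a-hexahydro-3H-isochromen-3-one | O=C1OC[C@@]2(C)CCC(C)=C[C@H]2/C1=C\c1ccc(O[Si](C(C)C)(C(C)C)C(C)C)c(OC)c1OCc1ccc(OC)cc1 | intermediate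
18 | (4E,4aR,8aS)-4-{2-hydroxy-3-methoxy-4-[(triisopropylsilyl)oxy]benzylidene}-6,8a-dimethyl-1,4,4a,7,8,8a-hexahydro-3H-isochromen-3-one | O=C1OC[C@@]2(C)CCC(C)=C[C@H]2/C1=C\c1ccc(O[Si](C(C)C)(C(C)C)C(C)C)c(OC)c1O | intermediate
19 | (4Z,4aR,8aS)-4-{2-hydroxy-3-methoxy-4-[(triisopropylsilyl)oxy]benzylidene}-6,8a-dimethyl-1,4,4a,7,8,8a-hexahydro-3H-isochromen-3-one | O=C1OC[C@@]2(C)CCC(C)=C[C@H]2/C1=C/c1ccc(O[Si](C(C)C)(C(C)C)C(C)C)c(OC)c1O | intermediate
20 | {(1S,2R)-2-[8-methoxy-2-oxo-7-[(triisopropylsilyl)oxy]-2H-chromen-3-yl]-1,4-dimethylcyclohex-3-en-1-yl}methanol | OC[C@@]1(C)CCC(C)=C[C@H]1c1cc2ccc(O[Si](C(C)C)(C(C)C)C(C)C)c(OC)c2oc1=O | intermediate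
21 | (1S,2R)-2-[8-methoxy-2-oxo-7-[(triisopropylsilyl)oxy]-2H-chromen-3-yl]-1,4-dimethylcyclohex-3-ene-1-carbaldehyde | O=C[C@@]1(C)CCC(C)=C[C@H]1c1cc2ccc(O[Si](C(C)C)(C(C)C)C(C)C)c(OC)c2oc1=O | intermediate
22 | ethyl 2-(triphenyl-λ5-phosphanylidene)propanoate | CCOC(=O)C(C)=P(c1ccccc1)(c1ccccc1)c1ccccc1 | starting material
23 | ethyl (2E)-3-(2,4-dihydroxy-3-methoxyphenyl)-2-methylprop-2-enoate | CCOC(=O)/C(C)=C/c1ccc(O)c(OC)c1O | intermediate
24 | ethyl (2Z)-3-(2,4-dihydroxy-3-methoxyphenyl)-2-methylprop-2-enoate | CCOC(=O)/C(C)=C\c1ccc(O)c(OC)c1O | intermediate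
25 | 7-hydroxy-8-methoxy-3-methyl-2H-chromen-2-one | COc1c(O)ccc2cc(C)c(=O)oc12 | intermediate
26 | 8-methoxy-3-methyl-7-[(triisopropylsilyl)oxy]-2H-chromen-2-one | COc1c(O[Si](C(C)C)(C(C)C)C(C)C)ccc2cc(C)c(=O)oc12 | intermediate
27 | 3-(bromomethyl)-8-methoxy-7-[(triisopropylsilyl)oxy]-2H-chromen-2-one | COc1c(O[Si](C(C)C)(C(C)C)C(C)C)ccc2cc(CBr)c(=O)oc12 | intermediate
28 | diethyl ({8-methoxy-2-oxo-7-[(triisopropylsilyl)oxy]-2H-chromen-3-yl}methyl)phosphonate | CCOP(=O)(OCC)Cc1cc2ccc(O[Si](C(C)C)(C(C)C)C(C)C)c(OC)c2oc1=O | intermediate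
29 | 8-methoxy-3-[(E)-2-{(1R,2R)-2-[8-methoxy-2-oxo-7-[(triisopropylsilyl)oxy]-2H-chromen-3-yl]-1,4-dimethylcyclohex-3-en-1-yl}ethenyl]-7-[(triisopropylsilyl)oxy]-2H-chromen-2-one | COc1c(O[Si](C(C)C)(C(C)C)C(C)C)ccc2cc(/C=C/[C@@]3(C)CCC(C)=C[C@H]3c3cc4ccc(O[Si](C(C)C)(C(C)C)C(C)C)c(OC)c4oc3=O)c(=O)oc12 | intermediate
30 | 7-hydroxy-3-[(E)-2-[(1R,2R)-2-(7-hydroxy-8-methoxy-2-oxo-2H-chromen-3-yl)-1,4-dimethylcyclohex-3-en-1-yl]ethenyl]-8-methoxy-2H-chromen-2-one | COc1c(O)ccc2cc(/C=C/[C@@]3(C)CCC(C)=C[C@H]3c3cc4ccc(O)c(OC)c4oc3=O)c(=O)oc12 | target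

Total step count: 19.
Longest linear sequence: 13 steps (steps 1–5, 8–13, 18 and 19).

Steps most likely to fail

Step 3. Methyl and silyloxymethyl differ little close to nitrogen, so the enamine may form as a mixture of geometries and the enantioselectivity may erode. Silanolate may also be lost from the enamine by β-elimination, and the catalyst may be consumed by aza-Michael addition to 4. The fallback sets the stereocentre after the annulation instead of during it. From 3 and 4 the same Michael–aldol annulation is run with pyrrolidine and acetic acid to give rac-4-{[(tert-butyldimethylsilyl)oxy]methyl}-4-methylcyclohex-2-en-1-one F1. Dehydrogenation with IBX in DMSO at 75 °C gives the achiral 4-{[(tert-butyldimethylsilyl)oxy]methyl}-4-methylcyclohexa-2,5-dien-1-one F2. A copper hydride catalyst made from Cu(OAc)2, one antipode of DTBM-SEGPHOS and (EtO)2MeSiH then reduces one of the two enantiotopic alkenes by conjugate reduction (desymmetrisation), and the route is rejoined at 7.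

Step 9. Proton loss from the activated ketone may occur toward C3 as well as toward C5, which would give regioisomeric enol triflates and, after coupling, a mixture of alkene isomers. The fallback lets the conjugate addition itself fix the enol position. From 10, TBSOTf and Et3N in CH2Cl2 convert the phosphonoacetate into its silyl ketene acetal and promote an intramolecular Mukaiyama–Michael addition. This leaves the C4–C5 enolate trapped as diethyl [(4aR,8aS)-6-[(tert-butyldimethylsilyl)oxy]-8a-methyl-3-oxo-3,4,4a,7,8,8a-hexahydro-1H-isochromen-4-yl]phosphonate F3. Horner–Wadsworth–Emmons reaction with 13 (NaH, THF) gives (4E,4aR,8aS)-6-[(tert-butyldimethylsilyl)oxy]-4-{3-methoxy-2-[(4-methoxybenzyl)oxy]-4-[(triisopropylsilyl)oxy]benzylidene}-8a-methyl-1,4,4a,7,8,8a-hexahydro-3H-isochromen-3-one F4. CsF and PhNTf2 in DME exchange silyl for triflyl without moving the double bond, and the route is rejoined at 16.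

Step 18. Addition of the allylic phosphonate anion to the hindered neopentyl aldehyde may be slow and reversible, so that the anion is lost instead by attack on a coumarin C4 or through its ring-centred resonance form. The fallback forms the bond at the unhindered terminal carbon of an alkene without any carbanion. From 21, methylenation with Ph3P=CH2 (MePPh3Br, KOtBu, THF, 0 °C) gives 3-[(1R,6R)-6-ethenyl-3,6-dimethylcyclohex-2-en-1-yl]-8-methoxy-7-[(triisopropylsilyl)oxy]-2H-chromen-2-one F5. The partner is made from 12 by Wittig reaction with ethyl (triphenyl-λ5-phosphanylidene)acetate in refluxing PhNEt2. This passes through ethyl (2E)-3-{2-hydroxy-3-methoxy-4-[(triisopropylsilyl)oxy]phenyl}prop-2-enoate F6 and its (2Z)-isomer, ethyl (2Z)-3-{2-hydroxy-3-methoxy-4-[(triisopropylsilyl)oxy]phenyl}prop-2-enoate F7, which lactonises to 8-methoxy-7-[(triisopropylsilyl)oxy]-2H-chromen-2-one F8. NBS in MeCN brominates the electron-rich C3 to give 3-bromo-8-methoxy-7-[(triisopropylsilyl)oxy]-2H-chromen-2-one F9. Heck coupling of F5 with F9 (Pd(OAc)2, P(o-tol)3, Et3N, DMF, 90 °C) should give the (E)-alkene, because the quaternary C1 offers no competing β-hydrogen, and the route is rejoined at 29.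

Further compounds
F1 | step 3 | rac-4-{[(tert-butyldimethylsilyl)oxy]methyl}-4-methylcyclohex-2-en-1-one | CC(C)(C)[Si](C)(C)OCC1(C)CCC(=O)C=C1
F2 | step 3 | 4-{[(tert-butyldimethylsilyl)oxy]methyl}-4-methylcyclohexa-2,5-dien-1-one | CC(C)(C)[Si](C)(C)OCC1(C)C=CC(=O)C=C1
F3 | step 9 | diethyl [(4aR,8aS)-6-[(tert-butyldimethylsilyl)oxy]-8a-methyl-3-oxo-3,4,4a,7,8,8a-hexahydro-1H-isochromen-4-yl]phosphonate | O=C1OC[C@@]2(C)CCC(O[Si](C)(C)C(C)(C)C)=C[C@H]2C1P(=O)(OCC)OCC
F4 | step 9 | (4E,4aR,8aS)-6-[(tert-butyldimethylsilyl)oxy]-4-{3-methoxy-2-[(4-methoxybenzyl)oxy]-4-[(triisopropylsilyl)oxy]benzylidene}-8a-methyl-1,4,4a,7,8,8a-hexahydro-3H-isochromen-3-one | O=C1OC[C@@]2(C)CCC(O[Si](C)(C)C(C)(C)C)=C[C@H]2/C1=C\c1ccc(O[Si](C(C)C)(C(C)C)C(C)C)c(OC)c1OCc1ccc(OC)cc1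
F5 | step 18 | 3-[(1R,6R)-6-ethenyl-3,6-dimethylcyclohex-2-en-1-yl]-8-methoxy-7-[(triisopropylsilyl)oxy]-2H-chromen-2-one | C=C[C@@]1(C)CCC(C)=C[C@H]1c1cc2ccc(O[Si](C(C)C)(C(C)C)C(C)C)c(OC)c2oc1=O
F6 | step 18 | ethyl (2E)-3-{2-hydroxy-3-methoxy-4-[(triisopropylsilyl)oxy]phenyl}prop-2-enoate | CCOC(=O)/C=C/c1ccc(O[Si](C(C)C)(C(C)C)C(C)C)c(OC)c1O
F7 | step 18 | ethyl (2Z)-3-{2-hydroxy-3-methoxy-4-[(triisopropylsilyl)oxy]phenyl}prop-2-enoate | CCOC(=O)/C=C\c1ccc(O[Si](C(C)C)(C(C)C)C(C)C)c(OC)c1O
F8 | step 18 | 8-methoxy-7-[(triisopropylsilyl)oxy]-2H-chromen-2-one | COc1c(O[Si](C(C)C)(C(C)C)C(C)C)ccc2ccc(=O)oc12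
F9 | step 18 | 3-bromo-8-methoxy-7-[(triisopropylsilyl)oxy]-2H-chromen-2-one | COc1c(O[Si](C(C)C)(C(C)C)C(C)C)ccc2cc(Br)c(=O)oc12
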